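Catalyst is conserved: free catalyst, its intermediates, spent catalyst and trapped intermediate add up to the 30 µM charged at every moment, and the steps under discussion give nothing back from the last two.

| flask | starting material | coupling partner | capture agent | free catalyst | impurity | temperature | remark | time |
|---|---|---|---|---|---|---|---|---|
| Wednesday's | 0.050 M | 0.040 M | 2.5 mM | 30 µM | 4.6 µM | 35 °C | the very flask that is asked about, followed so far |  |
| Monday's | 0.050 M | 0.040 M | 3.8 mM | 30 µM | 4.6 µM | 30 °C | run made earlier |  |
| flask | 0.050 M | 0.0400 M | 2.50 mM | 30 µM | 4.6 µM | 35 °C |  | 1.5 h |

| Wednesday's: time / min | Wednesday's: product / % | Monday's: time / s | Monday's: product / % |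
|---|---|---|---|
| 6.00 | 30.3 | 25.0 | 2.8 |
| 10.0 | 38.8 | 50.0 | 6.1 |
| 20.0 | 51.4 | 80.0 | 8.0 |
| 40.0 | 58.1 | 90.0 | 8.2 |
| 80.0 | 61.4 | 120 | 8.7 |

(each reading ± 1 percentage point)

- elm: at 1.5 h add free catalyst, 100 % of the amount charged, then wait 50 min
- larch: at 1.5 h raise the temperature by 20 K, then wait 50 min
- alder: at 1.5 h take out 90 % of the product then present, then wait 50 min
- ash: at 1.5 h add coupling partner, 50.0 % of the amount charged, then wait 50 min
- maple: change nothing and wait 50 min more

- product that was removed still counts
- steps under discussion: free catalyst + impurity -> spent catalyst; starting material + free catalyst <-> catalyst intermediate A; catalyst intermediate C -> free catalyst + product; catalyst intermediate C + capture agent -> trapped intermediate; catalyst intermediate A -> catalyst intermediate B; coupling partner + catalyst intermediate B <-> catalyst intermediate C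
- additions bring no volume worth counting

1. product, in percent of the starting material first charged, at 1.5 h
2. which option adds most product ("none" when 2 percentage points or less is all one gets) (elm / larch / alder / ash / maple / none)
3. product present, with what was taken out counted in, in percent of the starting material first charged, after larch
4. product present, with what was taken out counted in, in percent of the starting material first charged, after alder

How far may the flask go? Coupling partner is the limiting reagent, [coupling partner] of 0.0400 M against [starting material] of 0.050 M, so the ceiling is 80.0 % of the starting material. Wednesday's flask, the very one asked about, reads 61.4 % after 80.0 min, and its last doubling of time added 3.3 percentage points. It is flattening with room for 9.30 mM more product, so we take the catalyst to be dying.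

How much product does one catalyst buy? The impurity takes one catalyst each, leaving 25.4 µM in Wednesday's flask. Dividing the last product reading by that gives 1210: the turnover number, product made per catalyst that escaped the impurity. We carry it at this temperature and this capture agent charge.

What can each option spend? Elm's fresh 30 µM meets no impurity, we assume, so it brings a budget of 36.3 mM of product against the room of 9.30 mM, and should reach the ceiling. The other options bring no catalyst, so they draw on the old budget's remainder, which that last doubling shows to be small. We hold 61.4 % for "now" and expect larch and alder within 2 points of it.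

The forecast says 61.9 % and elm, on the ground that “Fresh catalyst (elm) meets no impurity”. It gives 62.5 % after alder, and 67 % after larch, above our reckoning.

The flask gives 62.8 % at 1.5 h. Elm adds 17 points, larch ends at 63.4 % and alder at 63.2 %.

    free catalyst + impurity → spent catalyst (k = 1.80 × 10⁵ M⁻¹ s⁻¹, Ea = 22.0 kJ mol⁻¹)
    starting material + free catalyst ⇌ catalyst intermediate A (K = 22.0 M⁻¹, k = 150 M⁻¹ s⁻¹, Ea = 36.0 kJ mol⁻¹, ΔH = −19.0 kJ mol⁻¹)
    catalyst intermediate C → free catalyst + product (k = 96.0 s⁻¹, Ea = 51.0 kJ mol⁻¹)
    catalyst intermediate C + capture agent → trapped intermediate (k = 31.0 M⁻¹ s⁻¹, Ea = 37.0 kJ mol⁻¹)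
    catalyst intermediate A → catalyst intermediate B (k = 80.0 s⁻¹, Ea = 53.0 kJ mol⁻¹)
    coupling partner + catalyst intermediate B ⇌ catalyst intermediate C (K = 1500 M⁻¹, k = 150 M⁻¹ s⁻¹, Ea = 45.0 kJ mol⁻¹, ΔH = −64.0 kJ mol⁻¹)
    (constants at 35 °C)

On 25.4 µM, this flask's 62.8 % comes to 1236 turnovers, against the 1210 we carried. Trapping of catalyst intermediate C is one part of why elm pays: with that step taken away, this flask stands at 80.0 % instead of 62.8 %, and elm's gain falls from 17 points to 0 points. Now take the same flask with 0.20 M of starting material: the same 25.4 µM at 1210 turnovers buys 30.7 mM, which is 15.4 % of that charge. The computed flask gives 15.8 %.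

(All runs are calculated with constants of no real substance; scatter was added.)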